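Compound numbers are those of the steps and the compound list below.

## Analysis of the target

Target 14 is (2S)-2-(3-hydroxy-4,5-dimethoxyphenyl)-7,8-dimethoxychroman-4-one, a flavanone. Ring A (C4a to C8a) carries methoxy groups at C7 and C8, ring C is the dihydropyranone (O1, C2, C3, C4), and ring B on C2 is a 3'-hydroxy-4',5'-dimethoxyphenyl group. C2 is the only stereocentre; with O1 > C1' > C3 > H it is S, so only absolute configuration has to be controlled. The sensitive element is the C2–O1 bond: it lies β to the C4 carbonyl and O1 is a phenoxide leaving group, so base (or hot acid) opens ring C by E1cB to the 2'-hydroxychalcone, which recloses without facial preference and racemises C2. The other points to watch are the single free phenol among four aryl methyl ethers, which must come from a building block in which it is already differentiated, and the electron-rich arenes. The difficulty is therefore less the skeleton than making C2 in one configuration and never exposing a C2-configured flavanone, or a β-hydroxy ketone precursor of it, to base. The strategy rests on the position of O1: it is bonded to the aromatic carbon C8a, between the methoxy-bearing C8 and the acyl-bearing C4a, while C2 is a secondary benzylic carbinol carbon. The aryl ether bond C8a–O1 can thus be formed last in ring C from a preformed (S)-alcohol without touching any bond at C2, provided C4 travels as a ketal.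

## Retrosynthetic reasoning

**14 to 13 (O–benzyl bond at C3').** The free phenol is carried as a benzyl ether. This group survives acid chloride formation, alkoxide, carbonate at 80 °C and aqueous acid, and it is removed by neutral hydrogenolysis, the one deprotection that cannot open ring C. The forward reaction must cleave only this benzylic C–O bond and leave the cyclic benzylic C2–O1 bond and the carbonyl alone.

**13 to 12 (the two C4–O bonds of a dioxolane).** The carbonyl is traced back to its ethylene ketal. The ketal is the precondition for the ring closure and is removed with acid at room temperature, the side from which the flavanone is configurationally safe.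

**12 to 11 (C8a–O1, the key disconnection).** Cutting the aryl ether bond on the ring A side leaves the stereocentre in an open-chain secondary alcohol, whose configuration is a matter of ketone reduction. Cutting O1–C2 instead would require substitution at a benzylic carbon or a reversible conjugate addition, both of which put C2 at stake. The forward reaction is an intramolecular palladium-catalysed O-arylation of the alcohol by the aryl bromide of 11. It must form the ether faster than the metal alkoxide is oxidised, and it must tolerate a bromide flanked on both sides.

**11 to 10 (C2–H bond).** The (S)-carbinol comes from the aryl ketone 10 by asymmetric transfer hydrogenation. The carbonyl lies between an aryl group and a CH2 group, the substitution pattern for which this reduction is most predictable.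

**10 to 7 and 8 (both C–O bonds at the future C4).** The β-keto ketal is opened to ynone 7 and ethylene glycol 8. The polarity of the ynone places both oxygens of the diol on the alkyne carbon that bears ring A and leaves the carbonyl at the future C2. The two oxidised carbons are therefore differentiated by construction. A 1,3-diketone would need selective mono-protection, and an aldol construction would put the free carbonyl at C4 and need an acid ketalisation of a dehydration-prone substrate.

**7 to 6 and 2 (the future C2–C3 bond).** The ynone is cut between the carbonyl carbon and the alkyne. This is the convergent union of the ring B acid chloride 6 with the ring A alkyne 2, and the coupling has to leave the aryl bromide of 2 untouched.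

**6 to 5 to 3, and 2 to 1.** Acid chloride 6 comes from acid 5, which comes from the commercial hydroxy acid 3 by exhaustive benzylation and saponification of the benzyl ester 4. Alkyne 2 comes from the commercial aldehyde 1 by one-carbon homologation; the aldehyde carbon becomes C4 and the added carbon becomes C3.

## Alternatives that were turned down

**Alternative 1:** Three bonds of ring C are cut at once (C4a–C4, C3–C4 and O1–C2). The ortho-iodophenol A2 of ring A and the ring B arylacetylene A3 would be joined with one carbonyl carbon by a palladium-catalysed carbonylative coupling in an amine; 6-endo addition of the phenol to the acylalkyne would then give flavone A1.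
- For: it is the most convergent plan, forms more skeletal bonds in one operation than the chosen closure, and reaches the full skeleton in fewer steps. On bond-forming economy it is clearly stronger.
- Against: A1 has an sp2 carbon at C2, so the only stereocentre would still have to be made by enantioselective conjugate reduction of the C2=C3 bond. A flavone is a vinylogous ester and a reluctant hydride acceptor, it tends to be reduced further at C4, and the flavanone would be released under reducing or basic conditions in which enolisation and ring opening threaten the new centre. In the carbonylative step 5-exo closure competes with the 6-endo mode, and A2 needs a regioselective iodination.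
- Comparison: the chosen route forms one bond in its key step, but C2 comes from the reduction of an ordinary aryl ketone and no flavanone is ever exposed to base. The price is the ketal and the steps leading to 11.

**Alternative 2:** O1–C2 and C3–C4 are cut. Acetal A5 would lose methanol under a chiral N-triflyl phosphoramide to give the methoxy-substituted ortho-quinone methide A6, which would add the ring B styrene A7 in an inverse-demand [4+2] cycloaddition to give the cis-4-methoxyflavan A4.
- For: ring C, two bonds and C2 would be made in one catalytic asymmetric step from two simple arenes. It is more convergent, and stereocontrol would sit in the ring-forming event itself, which the chosen plan does not offer.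
- Against: C4 arrives as a methyl ether, not a carbonyl. Two further operations (ether cleavage, oxidation of the carbinol) are needed at a benzylic position that ionises easily, since C4 is para to the 7-methoxy group and ortho to O1; elimination towards the flav-3-ene is invited, and the C4 stereocentre is made only to be destroyed. Styrene A7 is prone to acid-induced oligomerisation, and its addition is probably stepwise through a benzylic cation, so the configuration at C2 would depend on ion pairing with a large stabilised cation.
- Comparison: the chosen route is longer, but it delivers C4 at the correct oxidation level and sets C2 by a reduction whose facial sense is predictable.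

**Alternative 3:** C2–C3 and C4–C4a are cut. The racemic α-acetoxy aryl ether A9 would be ionised by a confined imidodiphosphorimidate acid. The aryloxy-stabilised cation would be attacked at the future C2 by ketene acetal A10, and the resulting dialkoxycarbenium ion would close onto C4a by Friedel–Crafts alkylation to give the diethyl ketal A8.
- For: on paper it is the shortest plan. Ring C, both C–C bonds and C2 come from racemic material in one enantioconvergent step, and C4 arrives at the ketone oxidation level, in the same kind of intermediate as 12. The closing position C4a is ortho to O1 and para to the 7-methoxy group, which is electronically right. In step economy it beats the chosen route.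
- Against: two untested events are stacked. One is ion-pair control over a long-lived cation stabilised by an aryloxy group and a trioxygenated ring B. The other is arene attack by a dialkoxycarbenium ion, which normally collapses to an open-chain ester faster than it alkylates an aromatic ring. A9 is a labile mixed acetal that would need reductive acetylation of an aryl ester.
- Comparison: in place of brevity, the chosen route uses only established reaction types, and its one uncertain event is a ring closure that cannot affect C2.

Key step: step 6

Remark on the chemistry: the (S,S)-configured RuCl(p-cymene)(TsDPEN) catalyst is assumed to reduce ketone 10 in the same facial sense as simple aryl alkyl ketones, the CH2–ketal arm taking the place of the methyl group of acetophenone.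

## Route

Step 1
Reactants: 1 2-bromo-3,4-dimethoxybenzaldehyde
Product: 2 2-bromo-1-ethynyl-3,4-dimethoxybenzene
Conditions: dimethyl (1-diazo-2-oxopropyl)phosphonate, K2CO3, MeOH, 0 °C to rt
Reagents that add atoms: dimethyl (1-diazo-2-oxopropyl)phosphonate, CC(=O)C(=[N+]=[N-])P(=O)(OC)OC
Why: Seyferth–Gilbert homologation in the Ohira–Bestmann variant: methoxide removes the acetyl group, the diazomethylphosphonate anion adds to the aldehyde, and loss of dimethyl phosphate and N2 with a 1,2-shift should give the terminal alkyne. The carbonate base leaves the aryl bromide untouched, which a dibromo-olefin route with butyllithium would not.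

Step 2
Reactants: 3 3-hydroxy-4,5-dimethoxybenzoic acid
Product: 5 3-(benzyloxy)-4,5-dimethoxybenzoic acid, via benzyl 3-(benzyloxy)-4,5-dimethoxybenzoate 4 (not isolated)
Conditions: BnBr, K2CO3, DMF, 60 °C; then NaOH, H2O/MeOH, 60 °C; then HCl (aq) to pH 2
Reagents that add atoms: benzyl bromide, BrCc1ccccc1; sodium hydroxide, [Na+].[OH-]
Why: Williamson alkylation of phenoxide and carboxylate gives the benzyl ether benzyl ester 4, and saponification in the same pot cleaves only the ester. The acid should be collected by acidification after the neutral by-products are washed out.

Step 3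
Reactants: 5 3-(benzyloxy)-4,5-dimethoxybenzoic acid; 2 2-bromo-1-ethynyl-3,4-dimethoxybenzene
Product: 7 1-[3-(benzyloxy)-4,5-dimethoxyphenyl]-3-(2-bromo-3,4-dimethoxyphenyl)prop-2-yn-1-one, via 3-(benzyloxy)-4,5-dimethoxybenzoyl chloride 6 (not isolated)
Conditions: (COCl)2, DMF (cat.), CH2Cl2, 0 °C to rt, evaporate; then 2, PdCl2(PPh3)2 (2 mol%), CuI (4 mol%), Et3N, THF, rt
Reagents that add atoms: none
Why: Acid chloride formation through the Vilsmeier-type chloroiminium salt, then acyl Sonogashira coupling. Zerovalent palladium inserts into the acyl C–Cl bond at room temperature far faster than into the electron-rich, doubly ortho-substituted C–Br bond of 2, so the bromide should be carried through intact.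

Step 4
Reactants: 7 1-[3-(benzyloxy)-4,5-dimethoxyphenyl]-3-(2-bromo-3,4-dimethoxyphenyl)prop-2-yn-1-one; 8 ethylene glycol
Product: 10 1-[3-(benzyloxy)-4,5-dimethoxyphenyl]-2-[2-(2-bromo-3,4-dimethoxyphenyl)-1,3-dioxolan-2-yl]ethan-1-one, via hydroxyethoxy enone 9 (not isolated)
Conditions: 8 (10 equiv), KOt-Bu (0.3 equiv), THF, 0 °C to rt
Reagents that add atoms: none
Why: Double oxa-Michael (double conjugate) addition of a diol to an ynone: the glycolate adds to the alkyne carbon bearing ring A to give enone 9, whose tethered hydroxyl closes 5-exo-trig onto the same carbon. The ynone polarity fixes the ketal at the future C4 and leaves the carbonyl at the future C2; excess diol suppresses bridging of two ynones, and catalytic base suffices because each addition regenerates alkoxide.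

Step 5
Reactants: 10 1-[3-(benzyloxy)-4,5-dimethoxyphenyl]-2-[2-(2-bromo-3,4-dimethoxyphenyl)-1,3-dioxolan-2-yl]ethan-1-one
Product: 11 (S)-1-[3-(benzyloxy)-4,5-dimethoxyphenyl]-2-[2-(2-bromo-3,4-dimethoxyphenyl)-1,3-dioxolan-2-yl]ethan-1-ol
Conditions: RuCl(p-cymene)[(S,S)-TsDPEN] (1 mol%), HCO2H/Et3N (5:2), EtOAc, 30 °C
Reagents that add atoms: none
Why: Noyori–Ikariya asymmetric transfer hydrogenation: hydride on ruthenium and the proton on the ligand nitrogen are delivered in an outer-sphere six-membered transition state in which the ketone aryl group lies under the η6-arene (CH/π attraction). With the (S,S)-ligand this should give the (S)-carbinol, as with acetophenone, since the priorities OH > aryl > CH2 are the same; loss of CO2 makes the reduction irreversible, and bromide, ketal and benzyl ether are not touched.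

Step 6
Reactants: 11 (S)-1-[3-(benzyloxy)-4,5-dimethoxyphenyl]-2-[2-(2-bromo-3,4-dimethoxyphenyl)-1,3-dioxolan-2-yl]ethan-1-ol
Product: 12 (2S)-2-[3-(benzyloxy)-4,5-dimethoxyphenyl]-7,8-dimethoxy-2,3-dihydrospiro[chromene-4,2'-[1,3]dioxolane]
Conditions: Pd(OAc)2 (5 mol%), 2-(di-tert-butylphosphino)-1,1'-binaphthyl (6 mol%), Cs2CO3 (1.5 equiv), toluene, 80 °C
Reagents that add atoms: none
Why: Pd(OAc)2 is reduced in the flask, and the bulky monophosphine holds a monoligated zerovalent palladium that inserts into the C8a–Br bond of 11, although this bond is flanked by the C8 methoxy group and the ketal-bearing C4a. Cs2CO3 deprotonates the coordinated C2 hydroxyl and bromide is displaced, giving a divalent arylpalladium alkoxide that is a seven-membered oxapalladacycle (Pd, C8a, C4a, C4, C3, C2, O). C–O reductive elimination from it forms C8a–O1 and closes the six-membered ring C; this is the intramolecular Buchwald–Hartwig etherification of a secondary alcohol with an aryl bromide, a known way to chromans. No stereocentre is created: neither the C2–O nor the C2–H bond is touched, so the (S) configuration from step 5 should be carried over with retention. The selectivity needed is reductive elimination over β-hydride elimination of the benzylic alkoxide, which would return ketone 10 with a debrominated arene and, if reversible, racemise C2. The di-tert-butylphosphino group and the two ortho substituents of the aryl ligand crowd the metal and accelerate reductive elimination, and the chelate ring holds the C2–H bond away from the open coordination site. Masking C4 as the dioxolane is what makes carbonate at 80 °C safe: a free β-hydroxy ketone would fragment by retro-aldol reaction and a free flavanone would open to the chalcone, whereas the ketal has no acidic α-hydrogen. The benzyl and methyl ethers are inert under these conditions.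

Step 7
Reactants: 12 (2S)-2-[3-(benzyloxy)-4,5-dimethoxyphenyl]-7,8-dimethoxy-2,3-dihydrospiro[chromene-4,2'-[1,3]dioxolane]
Product: 13 (2S)-2-[3-(benzyloxy)-4,5-dimethoxyphenyl]-7,8-dimethoxy-2,3-dihydro-4H-chromen-4-one
Conditions: 1 M HCl (aq)/THF (1:4), rt
Reagents that add atoms: water, O
Why: Acid-catalysed ketal hydrolysis through an oxocarbenium ion at C4 that is stabilised by O1 (ortho) and the 7-methoxy group (para), so dilute acid at room temperature should suffice. Under these conditions the flavanone is neither enolised nor opened, so C2 should be preserved; the benzyl ether stays.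

Step 8
Reactants: 13 (2S)-2-[3-(benzyloxy)-4,5-dimethoxyphenyl]-7,8-dimethoxy-2,3-dihydro-4H-chromen-4-one
Product: 14 (2S)-2-(3-hydroxy-4,5-dimethoxyphenyl)-7,8-dimethoxy-2,3-dihydro-4H-chromen-4-one
Conditions: H2 (1 atm), 10% Pd/C, EtOAc, rt
Reagents that add atoms: none
Why: Hydrogenolysis of the benzyl aryl ether under neutral conditions, which cannot open ring C. The primary benzylic C–O bond should react well before the cyclic secondary C2–O1 bond or the donor-substituted aryl ketone, so the reaction is stopped after uptake of one equivalent of H2.

## Compound list

1 | 2-bromo-3,4-dimethoxybenzaldehyde | COc1ccc(C=O)c(Br)c1OC | starting material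
2 | 2-bromo-1-ethynyl-3,4-dimethoxybenzene | COc1ccc(C#C)c(Br)c1OC | intermediate
3 | 3-hydroxy-4,5-dimethoxybenzoic acid | COc1cc(C(=O)O)cc(O)c1OC | starting material
4 | benzyl 3-(benzyloxy)-4,5-dimethoxybenzoate | COc1cc(C(=O)OCc2ccccc2)cc(OCc2ccccc2)c1OC | intermediate (not isolated)
5 | 3-(benzyloxy)-4,5-dimethoxybenzoic acid | COc1cc(C(=O)O)cc(OCc2ccccc2)c1OC | intermediate
6 | 3-(benzyloxy)-4,5-dimethoxybenzoyl chloride | COc1cc(C(=O)Cl)cc(OCc2ccccc2)c1OC | intermediate (not isolated)
7 | 1-[3-(benzyloxy)-4,5-dimethoxyphenyl]-3-(2-bromo-3,4-dimethoxyphenyl)prop-2-yn-1-one | COc1cc(C(=O)C#Cc2ccc(OC)c(OC)c2Br)cc(OCc2ccccc2)c1OC | intermediate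
8 | ethylene glycol (ethane-1,2-diol) | OCCO | starting material
9 | 1-[3-(benzyloxy)-4,5-dimethoxyphenyl]-3-(2-bromo-3,4-dimethoxyphenyl)-3-(2-hydroxyethoxy)prop-2-en-1-one (mixture of alkene isomers) | COc1cc(C(=O)C=C(OCCO)c2ccc(OC)c(OC)c2Br)cc(OCc2ccccc2)c1OC | intermediate (not isolated)
10 | 1-[3-(benzyloxy)-4,5-dimethoxyphenyl]-2-[2-(2-bromo-3,4-dimethoxyphenyl)-1,3-dioxolan-2-yl]ethan-1-one | COc1cc(C(=O)CC2(OCCO2)c2ccc(OC)c(OC)c2Br)cc(OCc2ccccc2)c1OC | intermediate
11 | (S)-1-[3-(benzyloxy)-4,5-dimethoxyphenyl]-2-[2-(2-bromo-3,4-dimethoxyphenyl)-1,3-dioxolan-2-yl]ethan-1-ol | COc1cc([C@@H](O)CC2(OCCO2)c2ccc(OC)c(OC)c2Br)cc(OCc2ccccc2)c1OC | intermediate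
12 | (2S)-2-[3-(benzyloxy)-4,5-dimethoxyphenyl]-7,8-dimethoxy-2,3-dihydrospiro[chromene-4,2'-[1,3]dioxolane] | COc1cc([C@@H]2CC3(OCCO3)c3ccc(OC)c(OC)c3O2)cc(OCc2ccccc2)c1OC | intermediate
13 | (2S)-2-[3-(benzyloxy)-4,5-dimethoxyphenyl]-7,8-dimethoxy-2,3-dihydro-4H-chromen-4-one | COc1cc([C@@H]2CC(=O)c3ccc(OC)c(OC)c3O2)cc(OCc2ccccc2)c1OC | intermediate
14 | (2S)-2-(3-hydroxy-4,5-dimethoxyphenyl)-7,8-dimethoxy-2,3-dihydro-4H-chromen-4-one | COc1cc([C@@H]2CC(=O)c3ccc(OC)c(OC)c3O2)cc(O)c1OC | target

## Step count and least certain steps

Total step count: 8. Longest linear sequence: 7 steps (3 to 14 through steps 2 to 8); step 1 is the only step on the second branch.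

**Step 6 (key step).** Oxidative addition at the doubly ortho-substituted C8a–Br bond may be slow. β-Hydride elimination from the benzylic palladium alkoxide may then compete with C–O reductive elimination; this would oxidise the carbinol, reduce the C–Br bond and, if reversible, erode the configuration at C2. The fallback sets out from 11 and returns at 12. An aromatic Finkelstein exchange (CuI, NaI, trans-N,N'-dimethylcyclohexane-1,2-diamine, dioxane, 110 °C) would give (S)-1-[3-(benzyloxy)-4,5-dimethoxyphenyl]-2-[2-(2-iodo-3,4-dimethoxyphenyl)-1,3-dioxolan-2-yl]ethan-1-ol F1. An Ullmann-type etherification with monovalent copper (CuI, 3,4,7,8-tetramethyl-1,10-phenanthroline, Cs2CO3, toluene, 110 °C) would then close ring C. Copper alkoxides do not readily undergo β-hydride elimination, so the oxidation–reduction leak of the palladium cycle is absent.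

**Step 4.** The second, ring-closing oxa-Michael addition may stall at the conjugated enol ether 9, because the receiving carbon is hindered by the ortho-bromo aryl group and the closure is reversible. Alkoxide attack at the carbonyl may also cleave the ynone. The fallback sets out from 7 and returns at 10. Propane-1,3-dithiol with NaOMe in MeOH/CH2Cl2 (−10 °C to rt) adds twice as the softer, more nucleophilic thiolate to give 1-[3-(benzyloxy)-4,5-dimethoxyphenyl]-2-[2-(2-bromo-3,4-dimethoxyphenyl)-1,3-dithian-2-yl]ethan-1-one F2. Oxidative exchange of the dithiane with the hypervalent iodine reagent PhI(OCOCF3)2 in MeCN in the presence of 8 would then give the dioxolane 10.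

**Step 5.** Hydride transfer next to the bulky, neopentyl-like ketal arm may be slow or show insufficient facial selectivity. The dioxolane may also open by retro-oxa-Michael reaction in the formic acid/amine medium. The fallback sets out from 10 and returns at 11. It replaces the transfer hydrogenation by a Corey–Bakshi–Shibata reduction ((R)-2-methyl-CBS-oxazaborolidine, BH3·SMe2, THF, −20 °C). This is a stoichiometric borane reduction in an aprotic neutral medium, with facial selection by the oxazaborolidine–ketone complex; the (R)-catalyst gives the (S)-carbinol for an aryl/CH2 ketone. This fallback makes no new compound (F0).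

**Step 3.** Palladium may insert into the aryl bromide once the acid chloride is used up, which leads to oligomerisation. Copper-mediated oxidative homocoupling of the alkyne and hydrolysis of the acid chloride by adventitious moisture are further risks. The fallback sets out from 6 and 2 and returns at 7 without any transition metal. Treating 6 with N,O-dimethylhydroxylamine hydrochloride and Et3N (CH2Cl2, 0 °C) gives 3-(benzyloxy)-N,4,5-trimethoxy-N-methylbenzamide F3. Deprotonating 2 with EtMgBr (THF, rt) gives [(2-bromo-3,4-dimethoxyphenyl)ethynyl]magnesium bromide F4 without halogen–metal exchange. Adding F4 to F3 (THF, 0 °C; cold aqueous NH4Cl quench) should deliver ynone 7 through the chelated tetrahedral adduct.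

**Step 8.** Over-reduction may compete with debenzylation: hydrogenation of the C4 carbonyl, or hydrogenolysis of the cyclic benzylic C2–O1 bond. The fallback sets out from 12 and returns at 14, replacing steps 7 and 8 in reversed order. Hydrogenolysis of 12 (H2, 10% Pd/C, EtOAc, rt) is carried out while C4 is still a ketal and gives 5-[(2S)-7,8-dimethoxy-2,3-dihydrospiro[chromene-4,2'-[1,3]dioxolan]-2-yl]-2,3-dimethoxyphenol F5. Hydrolysis of the dioxolane (1 M HCl (aq)/THF, rt) then gives 14, so the free ketone never meets the hydrogenation catalyst.

## Further compounds

F1 | step 6 | (S)-1-[3-(benzyloxy)-4,5-dimethoxyphenyl]-2-[2-(2-iodo-3,4-dimethoxyphenyl)-1,3-dioxolan-2-yl]ethan-1-ol | COc1cc([C@@H](O)CC2(OCCO2)c2ccc(OC)c(OC)c2I)cc(OCc2ccccc2)c1OC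
F2 | step 4 | 1-[3-(benzyloxy)-4,5-dimethoxyphenyl]-2-[2-(2-bromo-3,4-dimethoxyphenyl)-1,3-dithian-2-yl]ethan-1-one | COc1cc(C(=O)CC2(SCCCS2)c2ccc(OC)c(OC)c2Br)cc(OCc2ccccc2)c1OC
F0 | step 5 | none | none
F3 | step 3 | 3-(benzyloxy)-N,4,5-trimethoxy-N-methylbenzamide | CON(C)C(=O)c1cc(OC)c(OC)c(OCc2ccccc2)c1
F4 | step 3 | [(2-bromo-3,4-dimethoxyphenyl)ethynyl]magnesium bromide | COc1ccc(C#C[Mg]Br)c(Br)c1OC
F5 | step 8 | 5-[(2S)-7,8-dimethoxy-2,3-dihydrospiro[chromene-4,2'-[1,3]dioxolan]-2-yl]-2,3-dimethoxyphenol | COc1cc([C@@H]2CC3(OCCO3)c3ccc(OC)c(OC)c3O2)cc(O)c1OC
A1 | alternative 1 | 2-[3-(benzyloxy)-4,5-dimethoxyphenyl]-7,8-dimethoxy-4H-chromen-4-one (3'-benzyloxy-4',5',7,8-tetramethoxyflavone) | COc1cc(C2=CC(=O)c3ccc(OC)c(OC)c3O2)cc(OCc2ccccc2)c1OC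
A2 | alternative 1 | 6-iodo-2,3-dimethoxyphenol | COc1ccc(I)c(O)c1OC
A3 | alternative 1 | 1-(benzyloxy)-5-ethynyl-2,3-dimethoxybenzene | COc1cc(C#C)cc(OCc2ccccc2)c1OC
A4 | alternative 2 | (2S,4S)-2-[3-(benzyloxy)-4,5-dimethoxyphenyl]-4,7,8-trimethoxychromane (cis-3'-benzyloxy-4,4',5',7,8-pentamethoxyflavan) | COc1cc([C@@H]2C[C@H](OC)c3ccc(OC)c(OC)c3O2)cc(OCc2ccccc2)c1OC
A5 | alternative 2 | 6-(dimethoxymethyl)-2,3-dimethoxyphenol | COC(OC)c1ccc(OC)c(OC)c1O
A6 | alternative 2 | 2,3-dimethoxy-6-(methoxymethylidene)cyclohexa-2,4-dien-1-one | COC=C1C=CC(OC)=C(OC)C1=O
A7 | alternative 2 | 1-(benzyloxy)-5-ethenyl-2,3-dimethoxybenzene | COc1cc(C=C)cc(OCc2ccccc2)c1OC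
A8 | alternative 3 | (2S)-2-[3-(benzyloxy)-4,5-dimethoxyphenyl]-4,4-diethoxy-7,8-dimethoxychromane | COc1cc([C@@H]2CC(OCC)(OCC)c3ccc(OC)c(OC)c3O2)cc(OCc2ccccc2)c1OC
A9 | alternative 3 | [3-(benzyloxy)-4,5-dimethoxyphenyl](2,3-dimethoxyphenoxy)methyl acetate (racemic) | COc1cc(C(OC(C)=O)Oc2cccc(OC)c2OC)cc(OCc2ccccc2)c1OC
A10 | alternative 3 | 1,1-diethoxyethene | C=C(OCC)OCC
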